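Plan
Cuts: the C3 alcohol goes back to a 3-ketone carrying a C2 ester helper; C1–C2 (ring A) and C9–C10 (ring B) are cut together to an acyclic 3-oxo ester; C9–C11 is cut (sp3–sp2 coupling) into a primary alkyl iodide on ring C and a vinyl iodide; the C9'–C12 bond (Claisen) and the two C10' alkylations lead back to (R)-carvone.
Enabling feature (decalin half in triterpenoid numbering; ring C atoms primed): the C10 methyl, C10 and C1 form an isopropenyl group on C5, C2 is the α-carbon of the C3 ketone, and the C8 methylene is the trace of an (E)-C8=C9 alkene, so a C2 radical can close ring A (C1–C2), then ring B (C9–C10), and end as the exocyclic alkene.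
Forward order: ring C is taken intact from (R)-carvone and dressed (steps 1–9); the acyclic right chain is built from 4-pentyn-1-ol (steps 10–15); a Negishi coupling joins them (step 16); the keto ester is added (step 17); rings A and B close in one step (step 18); ester removal (step 19) and ketone reduction (step 20) finish.
Stereochemistry: C5' from carvone; C10' by alkylation anti to isopropenyl; C9' by a suprafacial Claisen shift from a cis-carveol-type alcohol; C5 by rhodium/BINAP conjugate addition; C10 and C9 from C5 plus the E alkene in the chair-like bicyclization; C3 by axial hydride delivery.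

Key step: step 18

Assumption: in step 13 (R)-BINAP is taken to deliver the isopropenyl group to the enoate face that gives the (3S)-configured adduct, following the usual facial model for (E)-configured acyclic acceptors; if the sense proves opposite, (S)-BINAP is used instead.

Route

Step 1
Reactants: 1 (R)-(−)-carvone
Product: 2 (5R)-2,6-dimethyl-5-(prop-1-en-2-yl)cyclohex-2-en-1-one (6-methylcarvone; C6 epimers)
Conditions: LiN(i-Pr)2, THF, −78 °C; MeI, −78 to 0 °C
Reagents that add atoms: iodomethane, CI
Why: Kinetic α'-deprotonation of the cross-conjugated enone and enolate alkylation; the new C6 centre need not be controlled because it is made planar again in step 2.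

Step 2
Reactants: 2 6-methylcarvone; 3 methyl acrylate
Product: 5 methyl 3-[(1S,6S)-1,3-dimethyl-2-oxo-6-(prop-1-en-2-yl)cyclohex-3-en-1-yl]propanoate, via ketene silyl acetal 4 (not isolated)
Conditions: LiN(i-Pr)2, THF, −78 °C; 3 premixed with Me3SiCl, −78 °C, short reaction time; 1 M HCl work-up
Reagents that add atoms: methyl acrylate (compound 3), C=CC(=O)OC
Why: Michael addition of the kinetic C6 lithium enolate to the acrylate, with silylation of the adduct ester enolate in the flask to stop a second, intramolecular Michael addition; the acrylate should approach anti to the neighbouring isopropenyl group, which sets the quaternary centre with the propanoate chain trans and the methyl cis to isopropenyl.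

Step 3
Reactants: 5 keto ester
Product: 6 methyl 3-[(1R,3S,4S,6R)-1,3-dimethyl-2-oxo-4-(prop-1-en-2-yl)-7-oxabicyclo[4.1.0]heptan-3-yl]propanoate (epoxide trans to isopropenyl)
Conditions: 30% H2O2, LiOH (0.2 equiv), MeOH, 0 °C
Reagents that add atoms: hydrogen peroxide, OO
Why: Weitz–Scheffer nucleophilic epoxidation, selective for the electron-poor enone alkene; axial attack of hydroperoxide at the β-carbon anti to the equatorial isopropenyl group should place the epoxide trans to it, and the methyl ester only exchanges degenerately in cold methanol.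

Step 4
Reactants: 6 epoxy ketone
Product: 7 methyl 3-[(1R,4R,6S)-4-hydroxy-1,3-dimethyl-6-(prop-1-en-2-yl)cyclohex-2-en-1-yl]propanoate (hydroxyl trans to isopropenyl)
Conditions: N2H4·H2O, AcOH (cat.), MeOH, 0 °C to rt
Reagents that add atoms: none
Why: Wharton transposition (hydrazone formation, epoxide opening, loss of dinitrogen) moves the oxygen to C7' and the alkene to C8'=C9'; the carbinol configuration is inherited from the epoxide C–O bond.

Step 5
Reactants: 7 allylic alcohol
Product: 8 methyl 3-[(1R,6S)-1,3-dimethyl-4-oxo-6-(prop-1-en-2-yl)cyclohex-2-en-1-yl]propanoate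
Conditions: Dess–Martin periodinane, CH2Cl2, rt
Reagents that add atoms: none
Why: Dess–Martin oxidation of the secondary allylic alcohol to the transposed enone, done so that the carbinol configuration can be reset; no stereocentre is formed.

Step 6
Reactants: 8 transposed enone
Product: 9 methyl 3-[(1R,4S,6S)-4-hydroxy-1,3-dimethyl-6-(prop-1-en-2-yl)cyclohex-2-en-1-yl]propanoate (hydroxyl cis to isopropenyl)
Conditions: NaBH4, CeCl3·7H2O, MeOH, −40 °C
Reagents that add atoms: none
Why: Luche 1,2-reduction; axial hydride delivery to the half-chair with equatorial isopropenyl should give the equatorial alcohol cis to isopropenyl, the same sense as in the reduction of carvone to cis-carveol, and the ester is inert.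

Step 7
Reactants: 9 cis allylic alcohol; 10 ethyl vinyl ether
Product: 12 methyl 3-[(1S,2S,6S)-1,3-dimethyl-2-(2-oxoethyl)-6-(prop-1-en-2-yl)cyclohex-3-en-1-yl]propanoate, via allyl vinyl ether 11 (not isolated)
Conditions: 10 (excess), Hg(OAc)2 (0.2 equiv), reflux; evaporate; toluene, 180 °C, sealed tube
Reagents that add atoms: ethyl vinyl ether (compound 10), C=COCC
Why: Vinyl ether exchange followed by Claisen rearrangement; the [3,3] shift is suprafacial on the ring, so the C7'–O configuration is transferred to the new C9'–C12 bond (cis to isopropenyl and to the C10' methyl) next to the quaternary carbon, and the alkene returns to C7'=C8'.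

Step 8
Reactants: 12 aldehyde
Product: 13 methyl 3-[(1S,2S,6S)-2-(2-hydroxyethyl)-1,3-dimethyl-6-(prop-1-en-2-yl)cyclohex-3-en-1-yl]propanoate
Conditions: NaBH4, MeOH, 0 °C
Reagents that add atoms: none
Why: Chemoselective borohydride reduction of the aldehyde in the presence of the methyl ester; no stereocentre is formed.

Step 9
Reactants: 13 primary alcohol
Product: 14 methyl 3-[(1S,2S,6S)-2-(2-iodoethyl)-1,3-dimethyl-6-(prop-1-en-2-yl)cyclohex-3-en-1-yl]propanoate
Conditions: I2, PPh3, imidazole, CH2Cl2, 0 °C to rt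
Reagents that add atoms: iodine, II
Why: Appel-type iodination of an unhindered primary alcohol through the alkoxyphosphonium salt; no stereocentre is touched.

Step 10
Reactants: 15 4-pentyn-1-ol
Product: 17 (E)-5-iodo-4-methylpent-4-en-1-ol, via alkenylalane 16 (not isolated)
Conditions: AlMe3 (3 equiv), Cp2ZrCl2 (0.25 equiv), CH2Cl2, 0 °C to rt; I2, THF, −30 to 0 °C
Reagents that add atoms: trimethylaluminium, C[Al](C)C; iodine, II
Why: Zirconium-catalysed Negishi carboalumination adds methyl and aluminium syn across the alkyne with aluminium at the terminus, and iodinolysis with retention gives the (E)-trisubstituted vinyl iodide.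

Step 11
Reactants: 17 iodo alcohol
Product: 18 (E)-5-iodo-4-methylpent-4-enal
Conditions: Dess–Martin periodinane, CH2Cl2, rt
Reagents that add atoms: none
Why: Dess–Martin oxidation of a primary alcohol under neutral conditions that leave the vinyl iodide untouched.

Step 12
Reactants: 18 aldehyde; 19 ethyl (triphenylphosphoranylidene)acetate
Product: 20 ethyl (2E,6E)-7-iodo-6-methylhepta-2,6-dienoate
Conditions: 19, CH2Cl2, rt
Reagents that add atoms: ethyl (triphenylphosphoranylidene)acetate (compound 19), CCOC(=O)C=P(c1ccccc1)(c1ccccc1)c1ccccc1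
Why: Wittig olefination with a stabilized ylide, which should give the (E)-enoate.

Step 13
Reactants: 20 dienoate; 21 potassium isopropenyltrifluoroborate
Product: 22 ethyl (3S,6E)-7-iodo-6-methyl-3-(prop-1-en-2-yl)hept-6-enoate
Conditions: 21, [Rh(cod)2]BF4 (3 mol %), (R)-BINAP (3.3 mol %), toluene/H2O 20:1, 105 °C
Reagents that add atoms: potassium isopropenyltrifluoroborate (compound 21), [K+].C=C(C)[B-](F)(F)F
Why: Rhodium-catalysed asymmetric conjugate addition of an alkenylboron reagent to the enoate; the BINAP complex of monovalent rhodium selects the enoate face and so sets C5 (S in this ester), while the isolated vinyl iodide is not an acceptor.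

Step 14
Reactants: 22 ester
Product: 24 ethyl (3R,6E)-7-iodo-2,2,6-trimethyl-3-(prop-1-en-2-yl)hept-6-enoate, via monomethyl ester 23 (not isolated)
Conditions: LiN(i-Pr)2, THF, −78 °C, MeI, to 0 °C; then LiN(i-Pr)2, DMPU, −78 °C, MeI, to rt
Reagents that add atoms: iodomethane, CI
Why: Two successive ester enolate methylations build the C4 gem-dimethyl carbon; C5 is not enolizable and keeps its configuration (the descriptor changes only by priority).

Step 15
Reactants: 24 gem-dimethyl ester
Product: 25 (3R,6E)-7-iodo-2,2,6-trimethyl-3-(prop-1-en-2-yl)hept-6-enal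
Conditions: i-Bu2AlH, CH2Cl2, −78 °C; aq. potassium sodium tartrate
Reagents that add atoms: none
Why: Partial reduction of a hindered ester, in which the tetrahedral aluminium acetal should survive at −78 °C and release the aldehyde on work-up; the aldehyde has no α-hydrogen.

Step 16
Reactants: 14 left iodide; 25 right vinyl iodide aldehyde
Product: 27 methyl 3-[(1S,2S,6S)-1,3-dimethyl-6-(prop-1-en-2-yl)-2-[(3E,7R)-4,8,8-trimethyl-9-oxo-7-(prop-1-en-2-yl)non-3-en-1-yl]cyclohex-3-en-1-yl]propanoate, via alkylzinc iodide 26 (not isolated)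
Conditions: 14, Zn dust, LiCl, THF, 40 °C; then 25, Pd(OAc)2 (3 mol %), SPhos (6 mol %), THF, rt
Reagents that add atoms: none
Why: Zinc insertion into the primary iodide and Negishi sp3–sp2 coupling form C9–C11 with retention of the E alkene geometry; the alkylzinc reagent tolerates the methyl ester and the hindered, non-enolizable aldehyde.

Step 17
Reactants: 27 coupled aldehyde; 28 ethyl diazoacetate
Product: 29 ethyl (5R,8E)-11-[(1S,5S,6S)-6-(3-methoxy-3-oxopropyl)-2,6-dimethyl-5-(prop-1-en-2-yl)cyclohex-2-en-1-yl]-4,4,8-trimethyl-3-oxo-5-(prop-1-en-2-yl)undec-8-enoate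
Conditions: 28, SnCl2 (0.2 equiv), CH2Cl2, rt
Reagents that add atoms: ethyl diazoacetate (compound 28), CCOC(=O)C=[N+]=[N-]
Why: Roskamp homologation (Lewis-acid-promoted addition of the diazo ester to the aldehyde, 1,2-hydride shift, loss of dinitrogen) gives the β-keto ester directly and leaves the methyl ester and all four alkenes alone.

Step 18
Reactants: 29 acyclic β-keto ester
Product: 32 bicyclic β-keto ester (2-ethoxycarbonyl-3-dehydro methyl lansiolate; C2 epimers), via ring A radical 30 (not isolated), via decalin radical 31 (not isolated)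
Conditions: Mn(OAc)3·2H2O (2.2 equiv), Cu(OAc)2·H2O (1 equiv), degassed AcOH, rt, 0.02 M
Reagents that add atoms: none
Why: Mn(OAc)3 oxidizes the enol of the β-keto ester to the electrophilic C2 radical, which adds to the terminal CH2 (C1) of the isopropenyl group on C5 and so closes ring A through the C1–C2 bond; the tertiary C10 radical 30 then adds to C9 of the (E)-C8=C9 alkene to close ring B, and Cu(OAc)2 oxidizes the tertiary C8 radical 31 to the less substituted exocyclic C8 methylene, the divalent copper being regenerated by a second equivalent of Mn(OAc)3. The closest known reaction type is the oxidative free-radical polycyclization of unsaturated β-keto esters with Mn(OAc)3 and Cu(OAc)2. Ring A closes in the 6-endo-trig mode and ring B closes in the 6-endo-trig mode. C10 and C9 are set by the C5 stereocentre, whose chain sits equatorial on ring A, together with the E geometry of the C8=C9 alkene in a chair-like transition state, which should give the trans ring fusion with the C9 side chain equatorial; C2 is not controlled and is removed in step 19. The step needs 6-endo attack at C1 in preference to attack at C10 or at the C8=C9 alkene, which the keto group inside the forming ring, the unhindered CH2 terminus and the tertiary product radical should secure; it also needs the alkenes of ring C to stay untouched, which their distance from every radical centre and the fast copper oxidation should secure.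

Step 19
Reactants: 32 bicyclic β-keto ester
Product: 33 3-dehydro methyl lansiolate (the 3-ketone)
Conditions: LiCl, DMSO, H2O, 140 °C
Reagents that add atoms: none
Why: Krapcho dealkoxycarbonylation is selective for the β-keto ester over the unactivated methyl ester and removes the C2 helper under neutral conditions that do not isomerize the exocyclic alkene.

Step 20
Reactants: 33 3-ketone
Product: 34 methyl lansiolate
Conditions: NaBH4, MeOH, 0 °C
Reagents that add atoms: none
Why: Borohydride reduction of the 4,4-dimethyl-3-ketone of a trans-decalin, where axial hydride delivery from the α face should give the equatorial 3β-alcohol; the methyl ester is not reduced.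

Compound list

1 | (R)-(−)-carvone | C=C(C)[C@@H]1CC=C(C)C(=O)C1 | starting material
2 | (5R)-2,6-dimethyl-5-(prop-1-en-2-yl)cyclohex-2-en-1-one (C6 epimers) | C=C(C)[C@@H]1CC=C(C)C(=O)C1C | intermediate
3 | methyl acrylate | C=CC(=O)OC | starting material
4 | methyl trimethylsilyl ketene acetal of 5 | C=C(C)[C@@H]1CC=C(C)C(=O)[C@@]1(C)CC=C(OC)O[Si](C)(C)C | intermediate
5 | methyl 3-[(1S,6S)-1,3-dimethyl-2-oxo-6-(prop-1-en-2-yl)cyclohex-3-en-1-yl]propanoate | C=C(C)[C@@H]1CC=C(C)C(=O)[C@@]1(C)CCC(=O)OC | intermediate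
6 | methyl 3-[(1R,3S,4S,6R)-1,3-dimethyl-2-oxo-4-(prop-1-en-2-yl)-7-oxabicyclo[4.1.0]heptan-3-yl]propanoate | C=C(C)[C@@H]1C[C@H]2O[C@@]2(C)C(=O)[C@@]1(C)CCC(=O)OC | intermediate
7 | methyl 3-[(1R,4R,6S)-4-hydroxy-1,3-dimethyl-6-(prop-1-en-2-yl)cyclohex-2-en-1-yl]propanoate | C=C(C)[C@@H]1C[C@@H](O)C(C)=C[C@@]1(C)CCC(=O)OC | intermediate
8 | methyl 3-[(1R,6S)-1,3-dimethyl-4-oxo-6-(prop-1-en-2-yl)cyclohex-2-en-1-yl]propanoate | C=C(C)[C@@H]1CC(=O)C(C)=C[C@@]1(C)CCC(=O)OC | intermediate
9 | methyl 3-[(1R,4S,6S)-4-hydroxy-1,3-dimethyl-6-(prop-1-en-2-yl)cyclohex-2-en-1-yl]propanoate | C=C(C)[C@@H]1C[C@H](O)C(C)=C[C@@]1(C)CCC(=O)OC | intermediate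
10 | ethyl vinyl ether | C=COCC | starting material
11 | allyl vinyl ether of 9 | C=C(C)[C@@H]1C[C@H](OC=C)C(C)=C[C@@]1(C)CCC(=O)OC | intermediate
12 | methyl 3-[(1S,2S,6S)-1,3-dimethyl-2-(2-oxoethyl)-6-(prop-1-en-2-yl)cyclohex-3-en-1-yl]propanoate | C=C(C)[C@@H]1CC=C(C)[C@H](CC=O)[C@@]1(C)CCC(=O)OC | intermediate
13 | methyl 3-[(1S,2S,6S)-2-(2-hydroxyethyl)-1,3-dimethyl-6-(prop-1-en-2-yl)cyclohex-3-en-1-yl]propanoate | C=C(C)[C@@H]1CC=C(C)[C@H](CCO)[C@@]1(C)CCC(=O)OC | intermediate
14 | methyl 3-[(1S,2S,6S)-2-(2-iodoethyl)-1,3-dimethyl-6-(prop-1-en-2-yl)cyclohex-3-en-1-yl]propanoate | C=C(C)[C@@H]1CC=C(C)[C@H](CCI)[C@@]1(C)CCC(=O)OC | intermediate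
15 | 4-pentyn-1-ol | C#CCCCO | starting material
16 | (E)-alkenyl(dimethyl)alane, O-dimethylaluminium alkoxide | C[Al](C)OCCC/C(C)=C/[Al](C)C | intermediate
17 | (E)-5-iodo-4-methylpent-4-en-1-ol | OCCC/C(C)=C/I | intermediate
18 | (E)-5-iodo-4-methylpent-4-enal | O=CCC/C(C)=C/I | intermediate
19 | ethyl (triphenylphosphoranylidene)acetate | CCOC(=O)C=P(c1ccccc1)(c1ccccc1)c1ccccc1 | starting material
20 | ethyl (2E,6E)-7-iodo-6-methylhepta-2,6-dienoate | CCOC(=O)/C=C/CC/C(C)=C/I | intermediate
21 | potassium isopropenyltrifluoroborate | [K+].C=C(C)[B-](F)(F)F | starting material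
22 | ethyl (3S,6E)-7-iodo-6-methyl-3-(prop-1-en-2-yl)hept-6-enoate | CCOC(=O)C[C@@H](C(C)=C)CC/C(C)=C/I | intermediate
23 | ethyl (3S,6E)-7-iodo-2,6-dimethyl-3-(prop-1-en-2-yl)hept-6-enoate (C2 epimers) | CCOC(=O)C(C)[C@@H](C(C)=C)CC/C(C)=C/I | intermediate
24 | ethyl (3R,6E)-7-iodo-2,2,6-trimethyl-3-(prop-1-en-2-yl)hept-6-enoate | CCOC(=O)C(C)(C)[C@@H](C(C)=C)CC/C(C)=C/I | intermediate
25 | (3R,6E)-7-iodo-2,2,6-trimethyl-3-(prop-1-en-2-yl)hept-6-enal | O=CC(C)(C)[C@@H](C(C)=C)CC/C(C)=C/I | intermediate
26 | alkylzinc iodide from 14 | C=C(C)[C@@H]1CC=C(C)[C@H](CC[Zn]I)[C@@]1(C)CCC(=O)OC | intermediate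
27 | methyl 3-[(1S,2S,6S)-1,3-dimethyl-6-(prop-1-en-2-yl)-2-[(3E,7R)-4,8,8-trimethyl-9-oxo-7-(prop-1-en-2-yl)non-3-en-1-yl]cyclohex-3-en-1-yl]propanoate | C=C(C)[C@@H]1CC=C(C)[C@H](CC/C=C(C)/CC[C@H](C(C)=C)C(C)(C)C=O)[C@@]1(C)CCC(=O)OC | intermediate
28 | ethyl diazoacetate | CCOC(=O)C=[N+]=[N-] | starting material
29 | ethyl (5R,8E)-11-[(1S,5S,6S)-6-(3-methoxy-3-oxopropyl)-2,6-dimethyl-5-(prop-1-en-2-yl)cyclohex-2-en-1-yl]-4,4,8-trimethyl-3-oxo-5-(prop-1-en-2-yl)undec-8-enoate | C=C(C)[C@@H]1CC=C(C)[C@H](CC/C=C(C)/CC[C@H](C(C)=C)C(C)(C)C(=O)CC(=O)OCC)[C@@]1(C)CCC(=O)OC | intermediate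
30 | ring A radical: tertiary C10 radical formed after C1–C2 closure (C2 epimers) | C=C(C)[C@@H]1CC=C(C)[C@H](CC/C=C(C)/CC[C@H]2C(C)(C)C(=O)C(C(=O)OCC)C[C]2C)[C@@]1(C)CCC(=O)OC | intermediate
31 | decalin radical: tertiary C8 radical formed after C9–C10 closure (C2 epimers) | C=C(C)[C@@H]1CC=C(C)[C@H](CC[C@H]2[C](C)CC[C@H]3C(C)(C)C(=O)C(C(=O)OCC)C[C@]23C)[C@@]1(C)CCC(=O)OC | intermediate
32 | bicyclic β-keto ester: 2-ethoxycarbonyl-3-dehydro methyl lansiolate (C2 epimers) | C=C(C)[C@@H]1CC=C(C)[C@H](CC[C@H]2C(=C)CC[C@H]3C(C)(C)C(=O)C(C(=O)OCC)C[C@]23C)[C@@]1(C)CCC(=O)OC | intermediate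
33 | 3-dehydro methyl lansiolate: methyl 3-[(1S,2S,6S)-1,3-dimethyl-6-(prop-1-en-2-yl)-2-{2-[(1S,4aR,8aR)-5,5,8a-trimethyl-2-methylidene-6-oxodecahydronaphthalen-1-yl]ethyl}cyclohex-3-en-1-yl]propanoate | C=C(C)[C@@H]1CC=C(C)[C@H](CC[C@H]2C(=C)CC[C@H]3C(C)(C)C(=O)CC[C@]23C)[C@@]1(C)CCC(=O)OC | intermediate
34 | methyl lansiolate: methyl 3-[(1S,2S,6S)-2-{2-[(1S,4aR,6S,8aR)-6-hydroxy-5,5,8a-trimethyl-2-methylidenedecahydronaphthalen-1-yl]ethyl}-1,3-dimethyl-6-(prop-1-en-2-yl)cyclohex-3-en-1-yl]propanoate | C=C(C)[C@@H]1CC=C(C)[C@H](CC[C@H]2C(=C)CC[C@H]3C(C)(C)[C@@H](O)CC[C@]23C)[C@@]1(C)CCC(=O)OC | target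

Step count

Total step count: 20 (9 for the left fragment, 6 for the right fragment, 5 after the union).
Longest linear sequence: 14 steps (steps 1–9, then steps 16–20).

Steps most likely to fail

First, step 18. The cyclized β-keto ester is still enolizable at C2 and may undergo a second one-electron oxidation followed by dehydrogenation or acetoxylation, eroding the product as it forms. The fallback sets out from 29. Chlorination at C2 with N-chlorosuccinimide and Mg(ClO4)2 (cat.) in EtOAc at rt should give the acyclic α-chloro β-keto ester F1 as a mixture of C2 epimers. Cyclization of this compound with Mn(OAc)3·2H2O and Cu(OAc)2·H2O in AcOH should give the bicyclic α-chloro β-keto ester F2, which can no longer enolize and so cannot be oxidized further. Zn dust in AcOH then removes the chlorine, and the route is rejoined at 32.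

Second, step 2. The ester enolate of the first adduct may add intramolecularly to the β-carbon of the enone (a second Michael addition that builds a bicyclo[2.2.2]octanone), or the ketone enolate may be silylated before it adds, or the acrylate may oligomerize. The fallback sets out from 2 and replaces the conjugate addition by an alkylation, for which no second addition is possible. The lithium enolate (LiN(i-Pr)2, THF/DMPU, −78 to 0 °C) is alkylated with tert-butyl(3-iodopropoxy)dimethylsilane, again anti to isopropenyl, to give (5S,6S)-6-[3-(tert-butyldimethylsilyloxy)propyl]-2,6-dimethyl-5-(prop-1-en-2-yl)cyclohex-2-en-1-one F3. CrO3/H2SO4 in acetone at 0 °C removes the silyl group and oxidizes the primary alcohol in one operation to 3-[(1S,6S)-1,3-dimethyl-2-oxo-6-(prop-1-en-2-yl)cyclohex-3-en-1-yl]propanoic acid F4. MeI and K2CO3 in DMF then give the methyl ester, and the route is rejoined at 5.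

Third, step 13. Enantiofacial selection may be insufficient with the small isopropenyl nucleophile, or the vinyl iodide may be consumed by the low-valent rhodium catalyst at 105 °C. The fallback sets out from 20 and uses an auxiliary in place of the catalyst. LiOH in THF/H2O, then aq. HCl, gives (2E,6E)-7-iodo-6-methylhepta-2,6-dienoic acid F5. Pivaloyl chloride and Et3N, then the lithium salt of (R)-4-phenyloxazolidin-2-one (made with n-BuLi), give (R)-3-[(2E,6E)-7-iodo-6-methylhepta-2,6-dienoyl]-4-phenyloxazolidin-2-one F6. Isopropenylmagnesium bromide with CuBr·SMe2 (1 equiv) in THF at −40 °C should add anti to the phenyl group of the chelated s-cis imide, faster than it attacks the vinyl iodide, and give (R)-3-[(3S,6E)-7-iodo-6-methyl-3-(prop-1-en-2-yl)hept-6-enoyl]-4-phenyloxazolidin-2-one F7 with the required configuration at C5. EtMgBr in EtOH/THF at 0 °C (bromomagnesium ethoxide) transfers the acyl group to ethanol with recovery of the auxiliary, and the route is rejoined at 22.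

Further compounds

F1 | step 18 | acyclic α-chloro β-keto ester | C=C(C)[C@@H]1CC=C(C)[C@H](CC/C=C(C)/CC[C@H](C(C)=C)C(C)(C)C(=O)C(Cl)C(=O)OCC)[C@@]1(C)CCC(=O)OC
F2 | step 18 | bicyclic α-chloro β-keto ester | C=C(C)[C@@H]1CC=C(C)[C@H](CC[C@H]2C(=C)CC[C@H]3C(C)(C)C(=O)C(Cl)(C(=O)OCC)C[C@]23C)[C@@]1(C)CCC(=O)OC
F3 | step 2 | (5S,6S)-6-[3-(tert-butyldimethylsilyloxy)propyl]-2,6-dimethyl-5-(prop-1-en-2-yl)cyclohex-2-en-1-one | C=C(C)[C@@H]1CC=C(C)C(=O)[C@@]1(C)CCCO[Si](C)(C)C(C)(C)C
F4 | step 2 | 3-[(1S,6S)-1,3-dimethyl-2-oxo-6-(prop-1-en-2-yl)cyclohex-3-en-1-yl]propanoic acid | C=C(C)[C@@H]1CC=C(C)C(=O)[C@@]1(C)CCC(=O)O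
F5 | step 13 | (2E,6E)-7-iodo-6-methylhepta-2,6-dienoic acid | OC(=O)/C=C/CC/C(C)=C/I
F6 | step 13 | (R)-3-[(2E,6E)-7-iodo-6-methylhepta-2,6-dienoyl]-4-phenyloxazolidin-2-one | O=C(/C=C/CC/C(C)=C/I)N1C(=O)OC[C@H]1c1ccccc1
F7 | step 13 | (R)-3-[(3S,6E)-7-iodo-6-methyl-3-(prop-1-en-2-yl)hept-6-enoyl]-4-phenyloxazolidin-2-one | O=C(C[C@@H](C(C)=C)CC/C(C)=C/I)N1C(=O)OC[C@H]1c1ccccc1
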